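**Plan**
1. Retrosynthesis: the vanillate is cut at the C6–O ester bond; the 8α-hydroxy-9-ene unit goes back to a C8=C9 alkene and the C8 methyl to an ester; the C4–isopropyl bond goes back to a ketone; the seven-membered ring is then opened at C7–C8 and C1–C10.
2. Enabling feature (daucane numbering: C1 quaternary ring-fusion carbon with methyl, C2 and C3 ring CH2, C4 isopropyl carbinol, C5 ring-fusion CH, C6 ester carbinol, C7 CH2, C8 methyl carbinol, C9=C10 alkene; α is the face of H5, β that of the C1 methyl): the seven-membered ring consists of a 2-oxygenated diene C1=C5–C6=C7, whose end C1 is the quaternary carbon of the five-membered ring, and a three-carbon unit C8–C9–C10.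
3. Forward: the five-membered ring comes from 3-methylcyclopentenone and is turned into a siloxydiene; a vinylcarbenoid cyclopropanates C6=C7 and the cis-divinylcyclopropane closes the seven-membered ring by a Cope shift (new bonds C7–C8 and C1–C10); C4, C5, C6 and C8–C10 are then adjusted and the vanillate is attached last.
4. Stereochemistry: C1 from a chiral dirhodium catalyst, relayed through the cyclopropane; C4 by organocerium addition opposite the C1 methyl; C5 by protonation of an enol; C6 by hydride delivery from the 4β-hydroxyl; C8 by epoxidation directed by the 6α-hydroxyl.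

Key step: step 7

Convention: C-locants and α/β in the Why lines follow the daucane numbering above; compound names use azulene numbering.
Assumption: Rh2(DOSP)4 catalysts are taken to induce the same sense on this enol ether as on styrene (S catalyst giving the (1R,2S)-cyclopropane with methyl aryldiazoacetates); followed through the boat Cope shift this points to the S catalyst for (R)-C1, and the R catalyst would be used with no other change if the opposite sense were found.

**Route**

Step 1
Reactants: 1 3-methylcyclopent-2-en-1-one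
Product: 2 2-iodo-3-methylcyclopent-2-en-1-one
Conditions: I2, pyridine, CH2Cl2, 0 °C to rt
Reagents that add atoms: iodine, [I][I]
Why: α-Iodination of an enone by conjugate addition of pyridine, iodination of the resulting enolate and elimination, C2 being the only position that can react in this way.

Step 2
Reactants: 2 2-iodo-3-methylcyclopent-2-en-1-one; 3 tributyl(1-ethoxyvinyl)stannane
Product: 5 2-acetyl-3-methylcyclopent-2-en-1-one, via ethoxyvinyl enone 4 (not isolated)
Conditions: Pd(PPh3)4 (5 mol %), CuI (10 mol %), DMF, 70 °C; then 1 M HCl, THF, rt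
Reagents that add atoms: water, O
Why: Stille coupling of the α-iodoenone with the 1-ethoxyvinyl stannane places a masked acetyl group on C2 without enolate chemistry, and dilute acid hydrolyses the enol ether to the methyl ketone.

Step 3
Reactants: 5 2-acetyl-3-methylcyclopent-2-en-1-one
Product: 6 2-[1-(tert-butyldimethylsilyloxy)vinyl]-3-methylcyclopent-2-en-1-one
Conditions: TBSOTf (1.05 equiv), Et3N, CH2Cl2, −78 to 0 °C
Reagents that add atoms: tert-butyldimethylsilyl trifluoromethanesulfonate, CC(C)(C)[Si](C)(C)OS(=O)(=O)C(F)(F)F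
Why: Soft enolisation with silyl triflate and amine, in which the acetyl carbonyl, twisted out of the enone plane by the flanking ring methyl group, is expected to react as an isolated methyl ketone and be silylated on its methyl side faster than the ring enone, giving the cross-conjugated 2-siloxydiene.

Step 4
Reactants: 7 methyl acetoacetate
Product: 8 methyl 2-diazo-3-oxobutanoate
Conditions: 4-AcNHC6H4SO2N3, Et3N, MeCN, 0 °C to rt
Reagents that add atoms: 4-acetamidobenzenesulfonyl azide, CC(=O)Nc1ccc(cc1)S(=O)(=O)N=[N+]=[N-]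
Why: Regitz diazo transfer to the doubly activated methylene of the β-keto ester.

Step 5
Reactants: 8 methyl 2-diazo-3-oxobutanoate
Product: 9 methyl 2-diazo-3-hydroxybutanoate
Conditions: NaBH4, MeOH, 0 °C
Reagents that add atoms: none
Why: Borohydride reduction of the ketone, the acceptor-substituted diazo ester being inert to NaBH4 at 0 °C.

Step 6
Reactants: 9 methyl 2-diazo-3-hydroxybutanoate
Product: 10 methyl 2-diazobut-3-enoate
Conditions: POCl3, Et3N, CH2Cl2, 0 °C to rt; kept cold in solution and used at once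
Reagents that add atoms: none
Why: Dehydration of the β-hydroxy diazo ester by E2 elimination of its dichlorophosphate gives the vinyldiazoacetate, which is not stored because it cyclises to a pyrazole on standing.

Step 7
Reactants: 6 2-[1-(tert-butyldimethylsilyloxy)vinyl]-3-methylcyclopent-2-en-1-one; 10 methyl 2-diazobut-3-enoate
Product: 12 methyl (8aR)-4-(tert-butyldimethylsilyloxy)-8a-methyl-3-oxo-1,2,3,5,8,8a-hexahydroazulene-6-carboxylate, via divinylcyclopropane 11 (not isolated)
Conditions: Rh2(S-DOSP)4 (dirhodium tetrakis[(S)-N-(4-dodecylphenylsulfonyl)prolinate], 1 mol %), 10 (2 equiv) added over 2 h, hexanes, −78 °C to rt; then toluene, 100 °C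
Reagents that add atoms: none
Why: The dirhodium catalyst decomposes 10 to a donor–acceptor vinylcarbenoid, which cyclopropanates the electron-rich, unhindered siloxyvinyl bond C6=C7 of 6 to give the cis-divinylcyclopropane 11; on warming, 11 undergoes a [3,3] shift in which C6–C8 breaks and C1–C10 forms. The closest known reaction type is the tandem cyclopropanation/Cope rearrangement (formal [4+3] cycloaddition) of vinyldiazoacetates with 2-siloxydienes, including dienes whose terminus becomes a quaternary carbon. The seven-membered ring closes by this sigmatropic shift through a boat transition state and not by an end-to-end cyclisation, which makes both ring alkenes (C5=C6 and C8=C9) cis. The one stereocentre that remains, C1, is controlled by the chiral catalyst, which fixes the configuration of C6 and C8 in 11, and the suprafacial boat shift passes it on to one face of C1. The step needs site selectivity (the enol ether alkene reacts, not the electron-poor tetrasubstituted enone alkene C1=C5), a cis arrangement of the two vinyl groups (the π-substituent of the alkene settles cis to the carbenoid vinyl group and trans to the ester) and enantioface control (catalyst in a hydrocarbon solvent at low temperature). Heating is planned because the C1 methyl group is the Z substituent that points into the boat.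

Step 8
Reactants: 12 methyl (8aR)-4-(tert-butyldimethylsilyloxy)-8a-methyl-3-oxo-1,2,3,5,8,8a-hexahydroazulene-6-carboxylate; 13 isopropylmagnesium chloride
Product: 14 methyl (3R,8aR)-4-(tert-butyldimethylsilyloxy)-3-hydroxy-8a-methyl-3-(propan-2-yl)-1,2,3,5,8,8a-hexahydroazulene-6-carboxylate
Conditions: anhydrous CeCl3, 13, THF, −78 °C; then 12, −78 °C; sat. aq NaHCO3
Reagents that add atoms: none
Why: Organocerium 1,2-addition to the vinylogous-ester carbonyl C4, the cerium reagent suppressing enolisation, β-hydride reduction and attack on the enoate, with the nucleophile expected on the α face opposite the C1 methyl group, which sets C4 (β-OH, α-isopropyl).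

Step 9
Reactants: 14 methyl (3R,8aR)-4-(tert-butyldimethylsilyloxy)-3-hydroxy-8a-methyl-3-(propan-2-yl)-1,2,3,5,8,8a-hexahydroazulene-6-carboxylate
Product: 15 (3R,8aR)-4-(tert-butyldimethylsilyloxy)-6-(hydroxymethyl)-8a-methyl-3-(propan-2-yl)-1,2,3,5,8,8a-hexahydroazulen-3-ol
Conditions: i-Bu2AlH (4 equiv), CH2Cl2, −78 to −40 °C; aq potassium sodium tartrate
Reagents that add atoms: none
Why: 1,2-Reduction of the α,β-unsaturated ester to the allylic alcohol by the aluminium hydride, the silyl enol ether being inert and the basic work-up sparing the acid-labile 3-siloxy allylic alcohol.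

Step 10
Reactants: 15 (3R,8aR)-4-(tert-butyldimethylsilyloxy)-6-(hydroxymethyl)-8a-methyl-3-(propan-2-yl)-1,2,3,5,8,8a-hexahydroazulen-3-ol
Product: 17 (3R,8aR)-4-(tert-butyldimethylsilyloxy)-6,8a-dimethyl-3-(propan-2-yl)-1,2,3,5,8,8a-hexahydroazulen-3-ol, via allylic mesylate 16 (not isolated)
Conditions: MsCl, Et3N, THF, −40 °C; then LiEt3BH, −40 to 0 °C
Reagents that add atoms: none
Why: Sulfonylation of the primary allylic alcohol (the tertiary C4 hydroxyl is too hindered at −40 °C) and SN2 hydride displacement, a standard basic deoxygenation of an allylic alcohol to a methyl group.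

Step 11
Reactants: 17 (3R,8aR)-4-(tert-butyldimethylsilyloxy)-6,8a-dimethyl-3-(propan-2-yl)-1,2,3,5,8,8a-hexahydroazulen-3-ol
Product: 18 (3R,3aR,8aR)-3-hydroxy-6,8a-dimethyl-3-(propan-2-yl)-2,3,3a,5,8,8a-hexahydroazulen-4(1H)-one
Conditions: Bu4NF, AcOH (1:1), THF, −20 to 0 °C
Reagents that add atoms: none
Why: Buffered desilylation and ketonisation, in which the enol is expected to be protonated at C5 from the α face opposite the C1 methyl group (trans ring fusion); the trans-fused ketone, with its carbonyl syn to the 4β-hydroxyl and anti to the isopropyl group, should also be the more stable epimer, and the acetic acid buffer disfavours retro-aldol cleavage and migration of the C8=C9 bond.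

Step 12
Reactants: 18 (3R,3aR,8aR)-3-hydroxy-6,8a-dimethyl-3-(propan-2-yl)-2,3,3a,5,8,8a-hexahydroazulen-4(1H)-one
Product: 19 (3R,3aS,4S,8aR)-6,8a-dimethyl-3-(propan-2-yl)-1,2,3,3a,4,5,8,8a-octahydroazulene-3,4-diol
Conditions: Me4NBH(OAc)3, MeCN/AcOH (1:1), −30 °C
Reagents that add atoms: none
Why: Hydroxyl-directed Evans–Saksena reduction, in which the borohydride bound to the 4β-oxygen delivers hydride to the β face of the C6 carbonyl and gives the 1,3-anti diol with the 6α-hydroxyl.

Step 13
Reactants: 19 (3R,3aS,4S,8aR)-6,8a-dimethyl-3-(propan-2-yl)-1,2,3,3a,4,5,8,8a-octahydroazulene-3,4-diol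
Product: 20 (3R,3aS,4S,6R,7S,8aR)-6,7-epoxy-6,8a-dimethyl-3-(propan-2-yl)decahydroazulene-3,4-diol
Conditions: VO(acac)2 (5 mol %), t-BuOOH, CH2Cl2, 0 °C to rt
Reagents that add atoms: tert-butyl hydroperoxide, CC(C)(C)OO
Why: Vanadium-catalysed hydroxyl-directed epoxidation, in which the homoallylic 6α-alkoxide delivers the peroxide oxygen to the α face of the only alkene, C8=C9, and so sets C8 and C9.

Step 14
Reactants: 20 (3R,3aS,4S,6R,7S,8aR)-6,7-epoxy-6,8a-dimethyl-3-(propan-2-yl)decahydroazulene-3,4-diol
Product: 21 (3R,3aS,4S,6R,7R,8aR)-6,8a-dimethyl-7-(phenylselanyl)-3-(propan-2-yl)decahydroazulene-3,4,6-triol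
Conditions: PhSeSePh, NaBH4, EtOH, 0 °C; then 20, reflux
Reagents that add atoms: diphenyl diselenide, c1ccc(cc1)[Se][Se]c1ccccc1
Why: SN2 opening of the trisubstituted epoxide by benzeneselenolate at the less substituted carbon C9 with inversion, giving the trans 8α-hydroxy 9β-selenide.

Step 15
Reactants: 21 (3R,3aS,4S,6R,7R,8aR)-6,8a-dimethyl-7-(phenylselanyl)-3-(propan-2-yl)decahydroazulene-3,4,6-triol
Product: 23 (3R,3aS,4S,6R,8aR)-6,8a-dimethyl-3-(propan-2-yl)-1,2,3,3a,4,5,6,8a-octahydroazulene-3,4,6-triol, via selenoxide 22 (not isolated)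
Conditions: 30% H2O2, pyridine, THF, 0 °C to rt
Reagents that add atoms: none
Why: Selenoxide syn-elimination, which can only take a hydrogen from C10 because C8 carries none, so the C9=C10 alkene and the tertiary allylic 8α-alcohol result.

Step 16
Reactants: 24 vanillic acid
Product: 26 4-(tert-butyldimethylsilyloxy)-3-methoxybenzoic acid, via bis-silyl vanillate 25 (not isolated)
Conditions: TBSCl (2.5 equiv), imidazole, DMF, rt; then AcOH/THF/H2O, rt
Reagents that add atoms: tert-butyldimethylsilyl chloride, CC(C)(C)[Si](C)(C)Cl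
Why: Silylation of phenol and acid followed by selective hydrolysis of the labile silyl ester leaves the phenol masked as its silyl ether.

Step 17
Reactants: 23 (3R,3aS,4S,6R,8aR)-6,8a-dimethyl-3-(propan-2-yl)-1,2,3,3a,4,5,6,8a-octahydroazulene-3,4,6-triol; 26 4-(tert-butyldimethylsilyloxy)-3-methoxybenzoic acid
Product: 28 (3R,3aS,4S,6R,8aR)-3,6-dihydroxy-6,8a-dimethyl-3-(propan-2-yl)-1,2,3,3a,4,5,6,8a-octahydroazulen-4-yl 4-(tert-butyldimethylsilyloxy)-3-methoxybenzoate, via mixed anhydride 27 (not isolated)
Conditions: 26, 2,4,6-Cl3C6H2COCl, Et3N, THF, rt; then 23, DMAP, toluene, 40 °C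
Reagents that add atoms: none
Why: Yamaguchi esterification, in which the mixed anhydride acylates the only secondary hydroxyl (C6) with retention while the two tertiary hydroxyls stay free.

Step 18
Reactants: 28 (3R,3aS,4S,6R,8aR)-3,6-dihydroxy-6,8a-dimethyl-3-(propan-2-yl)-1,2,3,3a,4,5,6,8a-octahydroazulen-4-yl 4-(tert-butyldimethylsilyloxy)-3-methoxybenzoate
Product: 29 (3R,3aS,4S,6R,8aR)-3,6-dihydroxy-6,8a-dimethyl-3-(propan-2-yl)-1,2,3,3a,4,5,6,8a-octahydroazulen-4-yl 4-hydroxy-3-methoxybenzoate
Conditions: Bu4NF, AcOH, THF, 0 °C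
Reagents that add atoms: none
Why: Fluoride cleaves the aryl silyl ether much faster than it attacks the benzoate, and the buffer protects the ester and the tertiary allylic alcohol.

**Compound list**
1 | 3-methylcyclopent-2-en-1-one | CC1=CC(=O)CC1 | starting material
2 | 2-iodo-3-methylcyclopent-2-en-1-one | CC1=C(I)C(=O)CC1 | intermediate
3 | tributyl(1-ethoxyvinyl)stannane | CCCC[Sn](CCCC)(CCCC)C(=C)OCC | starting material
4 | 2-(1-ethoxyvinyl)-3-methylcyclopent-2-en-1-one | CCOC(=C)C1=C(C)CCC1=O | intermediate (not isolated)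
5 | 2-acetyl-3-methylcyclopent-2-en-1-one | CC(=O)C1=C(C)CCC1=O | intermediate
6 | 2-[1-(tert-butyldimethylsilyloxy)vinyl]-3-methylcyclopent-2-en-1-one | CC1=C(C(=C)O[Si](C)(C)C(C)(C)C)C(=O)CC1 | intermediate
7 | methyl acetoacetate | CC(=O)CC(=O)OC | starting material
8 | methyl 2-diazo-3-oxobutanoate | CC(=O)C(=[N+]=[N-])C(=O)OC | intermediate
9 | methyl 2-diazo-3-hydroxybutanoate (racemic) | CC(O)C(=[N+]=[N-])C(=O)OC | intermediate
10 | methyl 2-diazobut-3-enoate | C=CC(=[N+]=[N-])C(=O)OC | intermediate
11 | methyl (1S,2R)-2-(tert-butyldimethylsilyloxy)-1-ethenyl-2-(2-methyl-5-oxocyclopent-1-en-1-yl)cyclopropane-1-carboxylate (ethenyl and cyclopentenyl groups cis) | COC(=O)[C@]1(C=C)C[C@@]1(O[Si](C)(C)C(C)(C)C)C2=C(C)CCC2=O | intermediate (not isolated)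
12 | methyl (8aR)-4-(tert-butyldimethylsilyloxy)-8a-methyl-3-oxo-1,2,3,5,8,8a-hexahydroazulene-6-carboxylate | COC(=O)C1=CC[C@@]2(C)CCC(=O)C2=C(O[Si](C)(C)C(C)(C)C)C1 | intermediate
13 | isopropylmagnesium chloride | CC(C)[Mg]Cl | starting material
14 | methyl (3R,8aR)-4-(tert-butyldimethylsilyloxy)-3-hydroxy-8a-methyl-3-(propan-2-yl)-1,2,3,5,8,8a-hexahydroazulene-6-carboxylate | COC(=O)C1=CC[C@@]2(C)CC[C@@](O)(C(C)C)C2=C(O[Si](C)(C)C(C)(C)C)C1 | intermediate
15 | (3R,8aR)-4-(tert-butyldimethylsilyloxy)-6-(hydroxymethyl)-8a-methyl-3-(propan-2-yl)-1,2,3,5,8,8a-hexahydroazulen-3-ol | OCC1=CC[C@@]2(C)CC[C@@](O)(C(C)C)C2=C(O[Si](C)(C)C(C)(C)C)C1 | intermediate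
16 | [(3R,8aR)-4-(tert-butyldimethylsilyloxy)-3-hydroxy-8a-methyl-3-(propan-2-yl)-1,2,3,5,8,8a-hexahydroazulen-6-yl]methyl methanesulfonate | CS(=O)(=O)OCC1=CC[C@@]2(C)CC[C@@](O)(C(C)C)C2=C(O[Si](C)(C)C(C)(C)C)C1 | intermediate (not isolated)
17 | (3R,8aR)-4-(tert-butyldimethylsilyloxy)-6,8a-dimethyl-3-(propan-2-yl)-1,2,3,5,8,8a-hexahydroazulen-3-ol | CC1=CC[C@@]2(C)CC[C@@](O)(C(C)C)C2=C(O[Si](C)(C)C(C)(C)C)C1 | intermediate
18 | (3R,3aR,8aR)-3-hydroxy-6,8a-dimethyl-3-(propan-2-yl)-2,3,3a,5,8,8a-hexahydroazulen-4(1H)-one (trans-fused) | O=C1CC(C)=CC[C@@]2(C)CC[C@@](O)(C(C)C)[C@H]12 | intermediate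
19 | (3R,3aS,4S,8aR)-6,8a-dimethyl-3-(propan-2-yl)-1,2,3,3a,4,5,8,8a-octahydroazulene-3,4-diol | O[C@H]1CC(C)=CC[C@@]2(C)CC[C@@](O)(C(C)C)[C@H]12 | intermediate
20 | (3R,3aS,4S,6R,7S,8aR)-6,7-epoxy-6,8a-dimethyl-3-(propan-2-yl)decahydroazulene-3,4-diol (epoxide oxygen cis to the 4-hydroxyl) | O[C@H]1C[C@@]3(C)O[C@H]3C[C@@]2(C)CC[C@@](O)(C(C)C)[C@H]12 | intermediate
21 | (3R,3aS,4S,6R,7R,8aR)-6,8a-dimethyl-7-(phenylselanyl)-3-(propan-2-yl)decahydroazulene-3,4,6-triol | O[C@H]1C[C@@](C)(O)[C@H]([Se]c3ccccc3)C[C@@]2(C)CC[C@@](O)(C(C)C)[C@H]12 | intermediate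
22 | (3R,3aS,4S,6R,7R,8aR)-7-(benzeneseleninyl)-6,8a-dimethyl-3-(propan-2-yl)decahydroazulene-3,4,6-triol | O[C@H]1C[C@@](C)(O)[C@H]([Se](=O)c3ccccc3)C[C@@]2(C)CC[C@@](O)(C(C)C)[C@H]12 | intermediate (not isolated)
23 | (3R,3aS,4S,6R,8aR)-6,8a-dimethyl-3-(propan-2-yl)-1,2,3,3a,4,5,6,8a-octahydroazulene-3,4,6-triol | O[C@H]1C[C@@](C)(O)C=C[C@@]2(C)CC[C@@](O)(C(C)C)[C@H]12 | intermediate
24 | vanillic acid (4-hydroxy-3-methoxybenzoic acid) | COc1cc(C(=O)O)ccc1O | starting material
25 | tert-butyldimethylsilyl 4-(tert-butyldimethylsilyloxy)-3-methoxybenzoate | COc1cc(C(=O)O[Si](C)(C)C(C)(C)C)ccc1O[Si](C)(C)C(C)(C)C | intermediate (not isolated)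
26 | 4-(tert-butyldimethylsilyloxy)-3-methoxybenzoic acid | COc1cc(C(=O)O)ccc1O[Si](C)(C)C(C)(C)C | intermediate
27 | 4-(tert-butyldimethylsilyloxy)-3-methoxybenzoic 2,4,6-trichlorobenzoic anhydride | COc1cc(C(=O)OC(=O)c2c(Cl)cc(Cl)cc2Cl)ccc1O[Si](C)(C)C(C)(C)C | intermediate (not isolated)
28 | (3R,3aS,4S,6R,8aR)-3,6-dihydroxy-6,8a-dimethyl-3-(propan-2-yl)-1,2,3,3a,4,5,6,8a-octahydroazulen-4-yl 4-(tert-butyldimethylsilyloxy)-3-methoxybenzoate | COc1cc(C(=O)O[C@H]2C[C@@](C)(O)C=C[C@@]3(C)CC[C@@](O)(C(C)C)[C@H]23)ccc1O[Si](C)(C)C(C)(C)C | intermediate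
29 | (3R,3aS,4S,6R,8aR)-3,6-dihydroxy-6,8a-dimethyl-3-(propan-2-yl)-1,2,3,3a,4,5,6,8a-octahydroazulen-4-yl 4-hydroxy-3-methoxybenzoate (CNP0243386.4) | COc1cc(C(=O)O[C@H]2C[C@@](C)(O)C=C[C@@]3(C)CC[C@@](O)(C(C)C)[C@H]23)ccc1O | target

**Step count and risks**
Total: 18 steps. Longest linear sequence: 14 steps (steps 1–3, 7–15, 17 and 18, from 3-methylcyclopent-2-en-1-one). The key step rests on close precedent and is judged less exposed than the three steps below.

1. Step 11. What may go wrong: protonation of the enol at C5 from the β face, because the isopropyl group screens the α face, which would give the cis ring fusion; or drift of the C8=C9 bond into conjugation with the new ketone. Fallback: the conjugation is made part of the plan, so that C5 is set under equilibrium control. The fallback sets out from 18 (any C5 ratio). DBU in CH2Cl2 should move the alkene to C7=C8 and equilibrate C5 to the trans-fused conjugated enone, 3-hydroxy-6,8a-dimethyl-3-(propan-2-yl)-2,3,3a,7,8,8a-hexahydroazulen-4(1H)-one F9. IBX in DMSO at 70 °C should dehydrogenate it to the linear dienone F10. Me4NBH(OAc)3 should reduce the carbonyl from the β face as in step 12 to the dienol F11. VO(acac)2 and t-BuOOH, now directed by the allylic 6α-hydroxyl, should give the 7α,8α-epoxy alcohol F12. NaAlH2(OCH2CH2OCH3)2 in THF should deliver hydride from the C6 alkoxide to C7 and open the epoxide to the 1,3-diol. The fallback comes back to the route at 23; steps 13–15 are then not needed.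

2. Step 8. What may go wrong: poor or reversed facial selectivity in the addition to C4, because the two faces of the ketone differ only in the methyl and ring-methylene substituents of C1. Fallback: C4 is erased and rebuilt by epoxidation, which puts oxygen, not carbon, on the more accessible face. The fallback sets out from 17 (either C4 epimer or the mixture). Oxalic acid in wet CH2Cl2 should cause loss of silanol and water (Stork–Danheiser transposition) to the dienone (8aR)-6,8a-dimethyl-3-(propan-2-yl)-1,5,8,8a-tetrahydroazulen-4(2H)-one F7. Weitz–Scheffer epoxidation (t-BuOOH, DBU, 0 °C) should add the peroxide to C4 from the face that the organocerium reagent took and give the 4β,5β-epoxy ketone F8 in that case. SmI2 in THF/MeOH at −78 °C should cleave the C5–O bond and, after protonation of the samarium enolate, give the β-hydroxy ketone. The fallback comes back to the route at 18.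

3. Step 3. What may go wrong: silylation of the ring carbonyl with loss of an α′ or γ proton, giving cyclopentadienyl or extended silyl dienol ethers in place of the acetyl enol ether. Fallback: the ring ketone is held at the alcohol oxidation level while the enol ether is formed, so that only one ketone can enolise. The fallback sets out from 2. Luche reduction (NaBH4, CeCl3·7H2O, MeOH) should give 2-iodo-3-methylcyclopent-2-en-1-ol F1. Stille coupling with 3 as in step 2 should give the enol ether 2-(1-ethoxyvinyl)-3-methylcyclopent-2-en-1-ol F2, and dilute acid the hydroxy ketone 1-(5-hydroxy-2-methylcyclopent-1-en-1-yl)ethan-1-one F3. Ac2O and pyridine should give the acetate 2-acetyl-3-methylcyclopent-2-en-1-yl acetate F4. TBSOTf and Et3N should then give the silyl dienol ether acetate F5. i-Bu2AlH at −78 °C should remove the acetate to give the dienol F6, and MnO2 in CH2Cl2 should oxidise the allylic alcohol. The fallback comes back to the route at 6.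

**Further compounds**
F1 | step 3 | 2-iodo-3-methylcyclopent-2-en-1-ol (racemic) | CC1=C(I)C(O)CC1
F2 | step 3 | 2-(1-ethoxyvinyl)-3-methylcyclopent-2-en-1-ol (racemic) | CCOC(=C)C1=C(C)CCC1O
F3 | step 3 | 1-(5-hydroxy-2-methylcyclopent-1-en-1-yl)ethan-1-one (racemic) | CC(=O)C1=C(C)CCC1O
F4 | step 3 | 2-acetyl-3-methylcyclopent-2-en-1-yl acetate (racemic) | CC(=O)OC1CCC(C)=C1C(C)=O
F5 | step 3 | 2-[1-(tert-butyldimethylsilyloxy)vinyl]-3-methylcyclopent-2-en-1-yl acetate (racemic) | CC(=O)OC1CCC(C)=C1C(=C)O[Si](C)(C)C(C)(C)C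
F6 | step 3 | 2-[1-(tert-butyldimethylsilyloxy)vinyl]-3-methylcyclopent-2-en-1-ol (racemic) | CC1=C(C(=C)O[Si](C)(C)C(C)(C)C)C(O)CC1
F7 | step 8 | (8aR)-6,8a-dimethyl-3-(propan-2-yl)-1,5,8,8a-tetrahydroazulen-4(2H)-one | CC1=CC[C@@]2(C)CCC(C(C)C)=C2C(=O)C1
F8 | step 8 | 3,3a-epoxide of F7 with the oxygen on the face of the 8a-methyl group (4β,5β-epoxy ketone in daucane numbering) | CC1=CC[C@@]2(C)CC[C@]3(C(C)C)O[C@]23C(=O)C1
F9 | step 11 | 3-hydroxy-6,8a-dimethyl-3-(propan-2-yl)-2,3,3a,7,8,8a-hexahydroazulen-4(1H)-one, trans-fused, configuration of 18 at C3, C3a and C8a | O=C1C=C(C)CC[C@@]2(C)CC[C@@](O)(C(C)C)[C@H]12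
F10 | step 11 | 3-hydroxy-6,8a-dimethyl-3-(propan-2-yl)-2,3,3a,8a-tetrahydroazulen-4(1H)-one, same configuration | O=C1C=C(C)C=C[C@@]2(C)CC[C@@](O)(C(C)C)[C@H]12
F11 | step 11 | 6,8a-dimethyl-3-(propan-2-yl)-1,2,3,3a,4,8a-hexahydroazulene-3,4-diol, configuration of 19 at C3, C3a, C4 and C8a | O[C@H]1C=C(C)C=C[C@@]2(C)CC[C@@](O)(C(C)C)[C@H]12
F12 | step 11 | 5,6-epoxide of F11 with the oxygen cis to the 4-hydroxyl | O[C@H]1[C@H]3O[C@@]3(C)C=C[C@@]2(C)CC[C@@](O)(C(C)C)[C@H]12
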